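The data come from a simulation with constants of no real substance, and the scatter is random.

The flask holds more partner than the violet run and less than the blue run, and its other charges match theirs. At 15.0 h the violet run reads 0.3% left-handed substrate and 46.3% right-handed substrate, and the blue run reads 0% and 43.4%.

| setting | violet | blue | flask |
|---|---|---|---|
| left-handed substrate | 0.050 M | 0.050 M | 0.050 M |
| right-handed substrate | 0.050 M | 0.050 M | 0.050 M |
| partner | 0.10 M | 0.22 M | 0.150 M |
| free catalyst | 0.75 mM | 0.75 mM | 0.75 mM |
| impurity | 0.33 mM | 0.33 mM | 0.33 mM |
| remark | run made earlier | run made earlier |  |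
| time |  |  | 20 h |

| run | time / h | right-handed substrate / % | left-handed substrate / % | left-handed product / % |
|---|---|---|---|---|
| violet | 1.33 | 49.1 | 9.8 | 40.9 |
| violet | 3.00 | 49.3 | 3.2 | 46.9 |
| violet | 6.00 | 47.8 | 0 | 48.4 |
| violet | 15.0 | 46.3 | 0.3 | 49.0 |
| blue | 4.00 | 47.1 | 0.1 | 50.2 |
| blue | 8.00 | 44.8 | 1.0 | 49.4 |
| blue | 12.0 | 43.9 | 0.3 | 50.5 |
| blue | 15.0 | 43.4 | 0 | 49.8 |

(scatter of a reading: 0.5 percentage points)

- whether the excess of right-handed substrate over left-handed substrate among what is left of the two reaches 99% by 20 h (no / yes)
- the highest excess of right-handed substrate over left-handed substrate among what is left of the two up to 20 h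

- free catalyst is single-handed; left-handed substrate and right-handed substrate are mirror images of each other, charged as a racemate, each of them at the stated concentration

One thing looks contradictory. An excess of 99% needs left-handed substrate near 0.251%, which is less than the scatter of 0.5 percentage points, so a single reading does not resolve it. Yet the excess can be reckoned as a count of time constants: the ratio of left-handed to right-handed substrate must fall by a natural logarithm of 5.29.

The violet readings 9.8% and 3.2% stand clear of the scatter. They give a decay constant of 0.670 h⁻¹ at c(partner) of about 0.0561 M, so the constant per unit of partner is 11.9 L mol⁻¹ h⁻¹. This reckoning is my own. In the flask, once the left-handed substrate has reacted, c(partner) stands near 0.100 M, which gives a pseudo-first-order constant of 1.19 h⁻¹. The first round, with that constant held throughout, gives 4.43 h.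

Going round again, c(partner) starts above that level, and the second-order loss then earns the natural logarithm of charge over surplus, 0.405 time constants. The second round gives the clearing time, the count still owed divided by the constant, of 4.09 h. That is shorter than the 20 h allowed.

The forecast says yes, with a top of 99.9%: “A small floor cannot be strictly excluded, but nothing demands one.”

The flask gives yes, with a top of >99.9%.

    partner + free catalyst + left-handed substrate → free catalyst + left-handed product (k = 40000 L² mol⁻² h⁻¹)
    partner + free catalyst + right-handed substrate → free catalyst + right-handed product (k = 270 L² mol⁻² h⁻¹)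
    partner + free catalyst → spent catalyst A (k = 0.310 L mol⁻¹ h⁻¹)
    free catalyst + impurity → spent catalyst B (k = 12000 L mol⁻¹ h⁻¹)
    free catalyst → spent catalyst C (k = 0.0420 h⁻¹)

The flask reaches the wanted excess at 3.24 h, earlier than the clearing time of 4.09 h. Its mean constant to that point is 1.63 h⁻¹, above 1.19 h⁻¹. At 2.00 h the flask holds 47.6% free catalyst and 44.0% spent catalyst B, in percent of the catalyst charged. In the blue run the surplus partner is 0.170 M, so the reckoned clearing time there is 2.48 h, shorter than the 4.00 h of its first reading. That reading shows left-handed substrate at 0.1%.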